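**Plan**
- Retrosynthesis: the C6 angelate and the C8–C9 epoxide oxygen are removed first, leaving a C8=C9 allylic alcohol with a 10α-hydroxyl. That alcohol is traced back to a C9=C10 olefin, ring B is opened at C9=C10, the isopropyl group is taken off C4, and finally C1–C10 and C5–C6 are cut in one operation.
- Enabling feature: C1 is quaternary (CH3, C2, C5, C10) and lies β to the C4 oxygen, with C5 α to it. Ring A is therefore a latent 3-methylcyclopent-2-en-1-one that takes a vinyl nucleophile (C10) at C1 and, as the C5 enolate, an aldehyde (C6).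
- Forward: ring A is bought; one three-component coupling places both arms of ring B on it trans; isopropyl is added at C4; ring B (seven-membered) closes by olefin metathesis at C9=C10. α-Epoxidation and a selenide transposition turn that olefin into the 10α-allylic alcohol; angeloylation at C6 and a hydroxyl-directed epoxidation finish.
- Stereochemistry: C8 (temporary) comes from (R,E)-pent-3-en-2-ol by Claisen chirality transfer, C1 from the chiral copper catalyst, C5 and C6 from the enolate face and the chair aldol, and C4 from attack anti to the C5 side chain. C10 comes from epoxidation anti to the C1 methyl, and the C8/C9 epoxide from oxygen delivery by the 10α-hydroxyl.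

Key step: step 3

**Remarks**
- Numbering used for every intermediate: C1 = fusion carbon with the angular methyl, C2, C3, C4 = isopropyl carbinol, C5 = fusion CH (ring A, five-membered); C6 (ester carbon), C7, C8 (methyl-bearing), C9, C10 (carbinol) complete ring B (seven-membered). β is the face of the C1 methyl, α the opposite face. Bicyclic compounds are named on the daucane skeleton and are all trans-fused (1β-CH3, 5α-H) with 4β-OH and 4α-isopropyl.
- Assumption: (R,E)-pent-3-en-2-ol is bought as a single enantiomer; it is also accessible from the racemate by lipase-catalysed acetylation.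

**Route**

Step 1
Reactants: 1 (R,E)-pent-3-en-2-ol; 2 triethyl orthoacetate
Product: 4 ethyl (3R,4E)-3-methylhex-4-enoate, via ketene acetal 3 (not isolated)
Conditions: 2 (excess), EtCO2H (cat.), 140 °C, EtOH distilled off
Reagents that add atoms: none
Why: Johnson–Claisen rearrangement: acid-catalysed exchange gives ketene acetal 3, whose [3,3] shift through a chair with the carbinol methyl equatorial transfers the configuration of 1 to the new C3 centre (future C8) and gives the E olefin.

Step 2
Reactants: 4 ethyl (3R,4E)-3-methylhex-4-enoate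
Product: 5 (3R,4E)-3-methylhex-4-enal
Conditions: i-Bu2AlH (1.05 equiv), CH2Cl2, −78 °C; aq potassium sodium tartrate
Reagents that add atoms: none
Why: Partial reduction of an ester with i-Bu2AlH at −78 °C should stop at the aldehyde oxidation level, and the stereocentre is β to the carbonyl and cannot epimerise.

Step 3
Reactants: 6 3-methylcyclopent-2-en-1-one; 7 vinylmagnesium bromide; 5 (3R,4E)-3-methylhex-4-enal
Product: 9 (2S,3R)-3-ethenyl-2-[(1S,3R,4E)-1-hydroxy-3-methylhex-4-en-1-yl]-3-methylcyclopentan-1-one, via magnesium enolate 8 (not isolated)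
Conditions: 7 (1.2 equiv), Cu(OTf)2 (3 mol %), chiral C2-symmetric imidazolinium chloride (carbene precursor, 4 mol %), Et2O–THF, −30 °C; then 5, −78 °C; aq NH4Cl
Reagents that add atoms: none
Why: Cu(OTf)2 is reduced by 7 to a monovalent copper–carbene species that carries the vinyl group, π-complexes 6, adds oxidatively at C1 to a trivalent copper intermediate and reductively eliminates to form C1–C10, releasing bromomagnesium enolate 8 with its nucleophilic carbon at C5; 8 then adds to 5 through a closed Zimmerman–Traxler chair to form C5–C6. The closest known reaction type is the copper-catalysed asymmetric conjugate addition of Grignard reagents to β-substituted cyclic enones that builds all-carbon quaternary centres, coupled with aldol capture of the magnesium enolate. No ring is closed. C1 is set by the chiral carbene on copper (ligand enantiomer chosen for the 3R enolate); C5 by approach of the aldehyde to the enolate face anti to the vinyl group, the flat sp2 arm taking the pseudo-axial site of the envelope, so that the two new arms end trans; C6 by the chair, in which the ring-fixed E enolate and an equatorial aldehyde chain give the anti aldol; C8 comes unchanged from 5. The step needs 1,4- rather than 1,2-addition and an enolate that stays at C5: copper secures the first, and the enone itself secures the second, since conjugate addition unmasks the enolate only between C4 and C5 and at −78 °C it is trapped before proton exchange can move it to C3. Because 5 is a single enantiomer, any enolate of the wrong hand ends as a separable diastereomer, which backs up the enantiopurity at C1.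

Step 4
Reactants: 9 (2S,3R)-3-ethenyl-2-[(1S,3R,4E)-1-hydroxy-3-methylhex-4-en-1-yl]-3-methylcyclopentan-1-one
Product: 10 (2S,3R)-2-[(1S,3R,4E)-1-(tert-butyldimethylsilyloxy)-3-methylhex-4-en-1-yl]-3-ethenyl-3-methylcyclopentan-1-one
Conditions: t-BuMe2SiOTf, 2,6-lutidine, CH2Cl2, −78 °C
Reagents that add atoms: tert-butyldimethylsilyl trifluoromethanesulfonate, CC(C)(C)[Si](C)(C)OS(=O)(=O)C(F)(F)F
Why: Silylation of a β-hydroxy ketone with a silyl triflate and a hindered base at −78 °C should outrun retro-aldol cleavage and elimination, and it masks the C6 hydroxyl for the organometallic step.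

Step 5
Reactants: 10 (2S,3R)-2-[(1S,3R,4E)-1-(tert-butyldimethylsilyloxy)-3-methylhex-4-en-1-yl]-3-ethenyl-3-methylcyclopentan-1-one; 11 isopropylmagnesium chloride
Product: 12 (1R,2S,3R)-2-[(1S,3R,4E)-1-(tert-butyldimethylsilyloxy)-3-methylhex-4-en-1-yl]-3-ethenyl-3-methyl-1-(propan-2-yl)cyclopentan-1-ol
Conditions: 11, CeCl3 (anhydrous), THF, −78 °C to 0 °C; aq NH4Cl
Reagents that add atoms: none
Why: CeCl3-promoted Grignard 1,2-addition suppresses enolisation and β-hydride reduction of the hindered ketone, and the nucleophile should enter the C4 carbonyl face anti to the adjacent C5 side chain, placing isopropyl α and hydroxyl β.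

Step 6
Reactants: 12 (1R,2S,3R)-2-[(1S,3R,4E)-1-(tert-butyldimethylsilyloxy)-3-methylhex-4-en-1-yl]-3-ethenyl-3-methyl-1-(propan-2-yl)cyclopentan-1-ol
Product: 13 6α-(tert-butyldimethylsilyloxy)-8βH-dauc-9-en-4β-ol
Conditions: second-generation Grubbs catalyst RuCl2(=CHPh)(PCy3)(H2IMes) (5 mol %), CH2Cl2 (dilute), 40 °C
Reagents that add atoms: none
Why: Ring-closing olefin metathesis joins C9 and C10 across the two trans-disposed arms to give the trans-fused seven-membered ring B with loss of propene; the tertiary alcohol and the silyl ether are inert to the catalyst.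

Step 7
Reactants: 13 6α-(tert-butyldimethylsilyloxy)-8βH-dauc-9-en-4β-ol
Product: 14 9α,10α-epoxy-6α-(tert-butyldimethylsilyloxy)-8βH-daucan-4β-ol
Conditions: mCPBA, CH2Cl2, 0 °C
Reagents that add atoms: 3-chloroperoxybenzoic acid, OOC(=O)c1cccc(Cl)c1
Why: Peracid epoxidation of the only olefin: the pseudo-axial C1 methyl shields the β face of C9=C10 while the C8 methyl lies pseudo-equatorial, so oxygen should be delivered to the α face, which fixes the C10 configuration.

Step 8
Reactants: 14 9α,10α-epoxy-6α-(tert-butyldimethylsilyloxy)-8βH-daucan-4β-ol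
Product: 17 6α-(tert-butyldimethylsilyloxy)dauc-8-ene-4β,10α-diol, via hydroxy selenide 15 (not isolated), via selenoxide 16 (not isolated)
Conditions: PhSeSePh, NaBH4, EtOH, reflux; then 30% H2O2, pyridine, THF, 0 °C to rt
Reagents that add atoms: none
Why: Epoxide-to-allylic-alcohol transposition by selenide opening and selenoxide syn-elimination: PhSe− should open the epoxide at C9 with inversion (C10 is neopentyl), leaving the C10 oxygen α, and the selenoxide should eliminate with the cis C8–H, away from the carbinol, to give the C8=C9 olefin.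

Step 9
Reactants: 17 6α-(tert-butyldimethylsilyloxy)dauc-8-ene-4β,10α-diol
Product: 18 dauc-8-ene-4β,6α,10α-triol
Conditions: Bu4NF, THF, rt
Reagents that add atoms: none
Why: Fluoride-induced desilylation frees the C6 hydroxyl; no other group in 17 responds to Bu4NF.

Step 10
Reactants: 18 dauc-8-ene-4β,6α,10α-triol; 19 angelic acid
Product: 21 6α-angeloyloxydauc-8-ene-4β,10α-diol, via mixed anhydride 20 (not isolated)
Conditions: 19, 2,4,6-trichlorobenzoyl chloride, Et3N, toluene, rt; then 18, 80 °C
Reagents that add atoms: none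
Why: Yamaguchi esterification through mixed anhydride 20, run without a nucleophilic amine catalyst so that the Z olefin of the angelate does not isomerise; the equatorial C6 hydroxyl should react ahead of the pseudo-axial, neopentyl C10 hydroxyl and the tertiary C4 hydroxyl.

Step 11
Reactants: 21 6α-angeloyloxydauc-8-ene-4β,10α-diol
Product: 22 target
Conditions: VO(acac)2 (cat.), t-BuOOH, CH2Cl2, 0 °C to rt
Reagents that add atoms: tert-butyl hydroperoxide, CC(C)(C)OO
Why: Hydroxyl-directed epoxidation: the vanadium alkoxide of the C10 allylic alcohol should deliver the peroxide oxygen to the same (α) face of C8=C9, setting C8 and C9, while the electron-poor angelate olefin is left alone.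

**Compound list**
1 | (R,E)-pent-3-en-2-ol | C[C@@H](O)/C=C/C | starting material
2 | triethyl orthoacetate | CCOC(C)(OCC)OCC | starting material
3 | ketene acetal, 1-ethoxy-1-[(2R,3E)-pent-3-en-2-yloxy]ethene | C=C(OCC)O[C@H](C)/C=C/C | intermediate
4 | ethyl (3R,4E)-3-methylhex-4-enoate | CCOC(=O)C[C@@H](C)/C=C/C | intermediate
5 | (3R,4E)-3-methylhex-4-enal | O=CC[C@@H](C)/C=C/C | intermediate
6 | 3-methylcyclopent-2-en-1-one | CC1=CC(=O)CC1 | starting material
7 | vinylmagnesium bromide | C=C[Mg]Br | starting material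
8 | magnesium enolate, bromomagnesium (3R)-3-ethenyl-3-methylcyclopent-1-en-1-olate | C=C[C@@]1(C)CCC(O[Mg]Br)=C1 | intermediate
9 | (2S,3R)-3-ethenyl-2-[(1S,3R,4E)-1-hydroxy-3-methylhex-4-en-1-yl]-3-methylcyclopentan-1-one | C=C[C@@]1(C)CCC(=O)[C@@H]1[C@@H](O)C[C@@H](C)/C=C/C | intermediate
10 | (2S,3R)-2-[(1S,3R,4E)-1-(tert-butyldimethylsilyloxy)-3-methylhex-4-en-1-yl]-3-ethenyl-3-methylcyclopentan-1-one | C=C[C@@]1(C)CCC(=O)[C@@H]1[C@@H](O[Si](C)(C)C(C)(C)C)C[C@@H](C)/C=C/C | intermediate
11 | isopropylmagnesium chloride | CC(C)[Mg]Cl | starting material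
12 | (1R,2S,3R)-2-[(1S,3R,4E)-1-(tert-butyldimethylsilyloxy)-3-methylhex-4-en-1-yl]-3-ethenyl-3-methyl-1-(propan-2-yl)cyclopentan-1-ol | C=C[C@@]1(C)CC[C@@](O)(C(C)C)[C@@H]1[C@@H](O[Si](C)(C)C(C)(C)C)C[C@@H](C)/C=C/C | intermediate
13 | 6α-(tert-butyldimethylsilyloxy)-8βH-dauc-9-en-4β-ol (8α-methyl) | CC(C)(C)[Si](C)(C)O[C@H]1C[C@@H](C)C=C[C@@]2(C)CC[C@@](O)(C(C)C)[C@H]12 | intermediate
14 | 9α,10α-epoxy-6α-(tert-butyldimethylsilyloxy)-8βH-daucan-4β-ol | CC(C)(C)[Si](C)(C)O[C@H]1C[C@@H](C)[C@H]2O[C@H]2[C@@]2(C)CC[C@@](O)(C(C)C)[C@H]12 | intermediate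
15 | hydroxy selenide, 6α-(tert-butyldimethylsilyloxy)-9β-(phenylselanyl)-8βH-daucane-4β,10α-diol | CC(C)(C)[Si](C)(C)O[C@H]1C[C@@H](C)[C@H]([Se]c2ccccc2)[C@@H](O)[C@@]2(C)CC[C@@](O)(C(C)C)[C@H]12 | intermediate
16 | selenoxide, 6α-(tert-butyldimethylsilyloxy)-9β-(phenylseleninyl)-8βH-daucane-4β,10α-diol | CC(C)(C)[Si](C)(C)O[C@H]1C[C@@H](C)[C@H]([Se](=O)c2ccccc2)[C@@H](O)[C@@]2(C)CC[C@@](O)(C(C)C)[C@H]12 | intermediate
17 | 6α-(tert-butyldimethylsilyloxy)dauc-8-ene-4β,10α-diol | CC(C)(C)[Si](C)(C)O[C@H]1CC(C)=C[C@@H](O)[C@@]2(C)CC[C@@](O)(C(C)C)[C@H]12 | intermediate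
18 | dauc-8-ene-4β,6α,10α-triol | O[C@H]1CC(C)=C[C@@H](O)[C@@]2(C)CC[C@@](O)(C(C)C)[C@H]12 | intermediate
19 | angelic acid, (Z)-2-methylbut-2-enoic acid | C/C=C(/C)C(=O)O | starting material
20 | mixed anhydride, angelic 2,4,6-trichlorobenzoic anhydride | C/C=C(/C)C(=O)OC(=O)c1c(Cl)cc(Cl)cc1Cl | intermediate
21 | 6α-angeloyloxydauc-8-ene-4β,10α-diol | C/C=C(/C)C(=O)O[C@H]1CC(C)=C[C@@H](O)[C@@]2(C)CC[C@@](O)(C(C)C)[C@H]12 | intermediate
22 | 6α-angeloyloxy-8α,9α-epoxydaucane-4β,10α-diol | C/C=C(/C)C(=O)O[C@H]1C[C@@]2(C)O[C@H]2[C@@H](O)[C@@]2(C)CC[C@@](O)(C(C)C)[C@H]12 | target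

**Count**
Total steps: 11. Longest linear sequence: 11 steps (1 to 22); 6 and 7 enter at step 3, 11 at step 5 and 19 at step 10.

**Steps most likely to fail**

Step 3. What may go wrong: vinyl transfer to the five-membered enone with low enantio-induction, and weak discrimination between the methyl and vinyl faces of enolate 8 when the aldehyde arrives, so that C1 or C5 epimers form in quantity. The fallback sets out from 6 and comes back at 10. Ethynyltrimethylsilane is hydroaluminated with i-Bu2AlH to diisobutyl[1-(trimethylsilyl)ethenyl]aluminium F1, which is added to 6 with Cu(OTf)2 and a chiral sulfonate-bearing imidazolinium salt as carbene precursor. This silylated vinyl surrogate is a known, highly selective way to vinyl-type quaternary centres on β-substituted cyclopentenones. The aluminium enolate F2 is trapped with 5 to give the α-silylvinyl aldol F3, in which the bulky silylated arm leaves only the face anti to it open to the aldehyde. Silylation (t-BuMe2SiOTf, 2,6-lutidine) gives the silyl ether F4, and protodesilylation of the vinylsilane (CF3CO2H, CH2Cl2, 0 °C) returns to 10.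

Step 8. What may go wrong: sluggish or wrongly directed opening of the hindered epoxide by the selenolate, or loss of material when the selenoxide eliminates toward C10 instead of C8. The fallback sets out from 13 and comes back at 15. Dihydroxylation of 13 with OsO4 (cat.) and N-methylmorpholine N-oxide, again anti to the C1 methyl, gives the 9α,10α-diol F5. SOCl2/Et3N closes the cyclic sulfite F6, and RuCl3 (cat.)/NaIO4 oxidises it to the cyclic sulfate F7, a much stronger electrophile than the epoxide. PhSe− (from PhSeSePh and NaBH4) opens it at C9 to the sodium sulfate monoester F8, and mild acid hydrolysis (aq H2SO4, THF) gives hydroxy selenide 15. This is then isolated and oxidised at low temperature (H2O2, pyridine) to reach 17.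

Step 10. What may go wrong: poor site selectivity, with acylation of the C10 hydroxyl alongside the C6 hydroxyl. The fallback sets out from 17 and comes back at 21. The C10 hydroxyl of 17 is capped with chloroacetic anhydride, pyridine and DMAP to give the C10 chloroacetate F9. HF·pyridine then removes the silyl group to give the C6 alcohol F10. The mixed-anhydride angeloylation of step 10 now meets a single secondary hydroxyl and gives the C6 angelate C10 chloroacetate F11. Thiourea and NaHCO3 in EtOH remove only the chloroacetate and deliver 21.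

Further compounds
F1 | step 3 | diisobutyl[1-(trimethylsilyl)ethenyl]aluminium | C=C([Si](C)(C)C)[Al](CC(C)C)CC(C)C
F2 | step 3 | diisobutylaluminium enolate of 3-methyl-3-[1-(trimethylsilyl)ethenyl]cyclopentanone (C1 as in 8) | C=C([Si](C)(C)C)[C@@]1(C)CCC(O[Al](CC(C)C)CC(C)C)=C1
F3 | step 3 | α-silylvinyl aldol (9 with SiMe3 on C10) | C=C([Si](C)(C)C)[C@@]1(C)CCC(=O)[C@@H]1[C@@H](O)C[C@@H](C)/C=C/C
F4 | step 3 | tert-butyldimethylsilyl ether of F3 | C=C([Si](C)(C)C)[C@@]1(C)CCC(=O)[C@@H]1[C@@H](O[Si](C)(C)C(C)(C)C)C[C@@H](C)/C=C/C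
F5 | step 8 | 6α-(tert-butyldimethylsilyloxy)-8βH-daucane-4β,9α,10α-triol | CC(C)(C)[Si](C)(C)O[C@H]1C[C@@H](C)[C@@H](O)[C@@H](O)[C@@]2(C)CC[C@@](O)(C(C)C)[C@H]12
F6 | step 8 | 9α,10α-cyclic sulfite of F5 | CC(C)(C)[Si](C)(C)O[C@H]1C[C@@H](C)[C@H]2OS(=O)O[C@H]2[C@@]2(C)CC[C@@](O)(C(C)C)[C@H]12
F7 | step 8 | 9α,10α-cyclic sulfate of F5 | CC(C)(C)[Si](C)(C)O[C@H]1C[C@@H](C)[C@H]2OS(=O)(=O)O[C@H]2[C@@]2(C)CC[C@@](O)(C(C)C)[C@H]12
F8 | step 8 | sodium 10α-sulfate of hydroxy selenide 15 | CC(C)(C)[Si](C)(C)O[C@H]1C[C@@H](C)[C@H]([Se]c2ccccc2)[C@@H](OS(=O)(=O)[O-])[C@@]2(C)CC[C@@](O)(C(C)C)[C@H]12.[Na+]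
F9 | step 10 | 10α-chloroacetoxy-6α-(tert-butyldimethylsilyloxy)dauc-8-en-4β-ol | CC(C)(C)[Si](C)(C)O[C@H]1CC(C)=C[C@@H](OC(=O)CCl)[C@@]2(C)CC[C@@](O)(C(C)C)[C@H]12
F10 | step 10 | 10α-chloroacetoxydauc-8-ene-4β,6α-diol | O[C@H]1CC(C)=C[C@@H](OC(=O)CCl)[C@@]2(C)CC[C@@](O)(C(C)C)[C@H]12
F11 | step 10 | 6α-angeloyloxy-10α-chloroacetoxydauc-8-en-4β-ol | C/C=C(/C)C(=O)O[C@H]1CC(C)=C[C@@H](OC(=O)CCl)[C@@]2(C)CC[C@@](O)(C(C)C)[C@H]12
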